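**Plan**
- Retrosynthesis: the quinone ring is taken back to its 1,4-dimethoxyarene. The side chain (C1' at the ring to C16') is then cut at C10'–C11', the bond between the two carbinol carbons, and last at the aryl–C1' bond.
- The C8 half is sulcatone (C11' to C16' with both methyl branches). The other half is the aldehyde left when the terminal isopropylidene of an (E,E)-farnesyl arene is cleaved, so C10' is its CHO carbon.
- Enabling feature: C11' bears O, CH3 and a CH2 arm, and the two carbon arms are too alike for face-selective attack on the ketone. Its oxygen can carry a 2,4,6-triisopropylbenzoyl (TIB) group whose C=O directs removal of the C11'–H and chelates lithium. This gives the configurationally stable tertiary carbanion (umpolung) that the O–C10'–C11'–O pattern demands.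
- Forward: aryllithium plus farnesyl bromide, terminal epoxide, cleavage to the aldehyde. Union with the lithiated sulcatyl TIB ester follows, with oxidation of the alkoxide in the same flask to the C10' ketone. Reduction, ester removal and formation of the quinone ring come last.
- Stereochemistry: C11' (S) comes from enzymatic reduction of sulcatone (R), Mitsunobu inversion (S), then retentive lithiation and retentive substitution. C10' (S) comes from catalyst-controlled CBS reduction with the fully substituted C11' as the large group. Both E alkenes come with farnesyl bromide.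

Key step: step 8

Remark on the chemistry: compounds 10, 11 and 12 are racemic at the carbon that becomes C10'. Step 7 flattens this centre to the aldehyde, so no control is needed there. Compounds 1, 4 and 7 and all reagents are taken to be catalogue items.

**Step 1**
Reactants: 1 6-methylhept-5-en-2-one (sulcatone)
Product: 2 (R)-6-methylhept-5-en-2-ol
Conditions: Lactobacillus brevis alcohol dehydrogenase, NADP+ (cat.), MgCl2, i-PrOH, phosphate buffer pH 7, 30 °C
Reagents that add atoms: none
Why: Biocatalytic asymmetric transfer hydrogenation, in which the anti-Prelog enzyme tells the methyl arm from the long arm in its two binding pockets and should deliver hydride to give the R carbinol while i-PrOH recycles the cofactor.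

**Step 2**
Reactants: 2 (R)-6-methylhept-5-en-2-ol
Product: 3 (S)-6-methylhept-5-en-2-yl 2,4,6-triisopropylbenzoate
Conditions: 2,4,6-triisopropylbenzoic acid, PPh3, DIAD, THF, 0 °C to rt
Reagents that add atoms: 2,4,6-triisopropylbenzoic acid, CC(C)c1cc(C(C)C)c(C(=O)O)c(C(C)C)c1
Why: Mitsunobu reaction, in which the carboxylate displaces the activated oxygen at the carbinol carbon in SN2 fashion (inversion, R to S), which also avoids attack of a secondary alcohol on the very hindered acyl carbon.

**Step 3**
Reactants: 4 4-methoxy-2-methylphenol
Product: 5 2-bromo-4-methoxy-6-methylphenol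
Conditions: NBS, CH2Cl2, 0 °C
Reagents that add atoms: NBS, O=C1CCC(=O)N1Br
Why: Electrophilic aromatic bromination, in which the free OH is the strongest director and, with its para carbon blocked by OMe and one ortho carbon by CH3, should send bromine to the remaining ortho carbon.

**Step 4**
Reactants: 5 2-bromo-4-methoxy-6-methylphenol
Product: 6 1-bromo-2,5-dimethoxy-3-methylbenzene
Conditions: MeI, K2CO3, acetone, reflux
Reagents that add atoms: MeI, CI
Why: Williamson ether synthesis on the phenoxide, which gives a hydroquinone dimethyl ether that tolerates organolithiums, hydrides and periodic acid.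

**Step 5**
Reactants: 6 1-bromo-2,5-dimethoxy-3-methylbenzene; 7 (2E,6E)-farnesyl bromide
Product: 9 1-[(2E,6E)-3,7,11-trimethyldodeca-2,6,10-trienyl]-2,5-dimethoxy-3-methylbenzene (farnesyl arene), via aryllithium 8 (not isolated)
Conditions: n-BuLi, THF, −78 °C; then 7, −78 °C to rt
Reagents that add atoms: n-BuLi, [Li]CCCC (its lithium stands in 8 only)
Why: Bromine–lithium exchange followed by SN2 allylation at the primary allylic carbon, a standard way to prenylated hydroquinone ethers that leaves both E alkenes untouched.

**Step 6**
Reactants: 9 farnesyl arene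
Product: 11 3-[(3E,7E)-9-(2,5-dimethoxy-3-methylphenyl)-3,7-dimethylnona-3,7-dienyl]-2,2-dimethyloxirane (racemic), via bromohydrin 10 (not isolated)
Conditions: NBS (1.05 equiv), THF/H2O, 0 °C; then K2CO3, MeOH, rt
Reagents that add atoms: water, O (the epoxide oxygen); NBS, O=C1CCC(=O)N1Br (its bromine stands in 10 only)
Why: Terminal-selective bromohydrin formation in aqueous THF (the most exposed isopropylidene alkene takes up bromonium, water opens it at the tertiary carbon, and alkene attack at 0 °C should outrun ring bromination) followed by Williamson-type ring closure.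

**Step 7**
Reactants: 11 terminal epoxide
Product: 13 (4E,8E)-10-(2,5-dimethoxy-3-methylphenyl)-4,8-dimethyldeca-4,8-dienal, via glycol 12 (not isolated)
Conditions: H5IO6, THF/H2O, 0 °C
Reagents that add atoms: water, O (enters glycol 12 at the tertiary carbon and leaves again in acetone)
Why: Acid-induced opening of the epoxide and Malaprade cleavage of the resulting glycol, which removes the three terminal carbons and leaves C10' as the aldehyde carbon while alkenes and aryl ethers are inert.

**Step 8**
Reactants: 3 (S)-6-methylhept-5-en-2-yl 2,4,6-triisopropylbenzoate; 13 (4E,8E)-10-(2,5-dimethoxy-3-methylphenyl)-4,8-dimethyldeca-4,8-dienal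
Product: 16 (2E,6E,11S)-1-(2,5-dimethoxy-3-methylphenyl)-3,7,11,15-tetramethyl-10-oxohexadeca-2,6,14-trien-11-yl 2,4,6-triisopropylbenzoate (C10' ketone), via organolithium 14 (not isolated), via lithium alkoxide 15 (not isolated)
Conditions: 3 (1.3 equiv), s-BuLi (1.2 equiv), TMEDA, CPME, −60 °C, 2 h; 13 (1.0 equiv), −78 °C; PhS(Cl)=N-t-Bu (1.6 equiv), −78 °C to rt
Reagents that add atoms: s-BuLi, [Li]C(C)CC (its lithium stands in 14 and 15 only)
Why: The ester C=O of 3 binds s-BuLi/TMEDA and steers it to the neighbouring C11'–H (complex-induced proximity), so deprotonation with retention gives the dipole-stabilised, O-chelated tertiary organolithium 14, which should hold its configuration at −60 °C and below, while the two ortho isopropyl groups shield the ester carbon from attack and from 1,2-acyl shift. 14 adds to the CHO carbon of 13 on its lithium-bearing face (SE2 with retention) and so forms the C10'–C11' bond at the fully substituted carbon, after which lithium alkoxide 15 attacks sulfur of the sulfinimidoyl chloride and loses the C10'–H through a five-membered cyclic transition state to give ketone 16. The closest known reaction types are the Hoppe-type alpha-lithiation and carbonyl trapping of hindered benzoates of secondary dialkyl carbinols and the one-flask organolithium addition/Mukaiyama sulfinimidoyl chloride oxidation of aldehydes to ketones, and no ring is closed. C11' (S) is controlled only by the configuration of 3 through two retentive events, whereas C10' would form without useful control because the CH3 and CH2 arms on C11' are nearly equal in size, so it is erased at once and set in step 9. The selectivity needed is directed C–H removal instead of allylic metalation of 3 (chelation and low temperature, and the trisubstituted alkene cannot be carbolithiated through a four- or five-membered ring) and 1,2-addition instead of enolisation or benzylic-allylic deprotonation of 13 (most electrophilic carbonyl class, −78 °C, 3 kept in excess over s-BuLi so that no free base meets 13). Oxidation at −78 °C also consumes the alkoxide before it can pull the acyl group from the tertiary to the secondary oxygen.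

**Step 9**
Reactants: 16 C10' ketone
Product: 17 (2E,6E,10S,11S)-1-(2,5-dimethoxy-3-methylphenyl)-10-hydroxy-3,7,11,15-tetramethylhexadeca-2,6,14-trien-11-yl 2,4,6-triisopropylbenzoate
Conditions: (R)-1-methyl-3,3-diphenyltetrahydro-1H,3H-pyrrolo[1,2-c][1,3,2]oxazaborole ((R)-Me-CBS, 30 mol %), catecholborane, toluene, −40 to −20 °C
Reagents that add atoms: none
Why: Corey–Bakshi–Shibata reduction, in which the ketone binds the catalyst boron through the lone pair anti to the fully substituted C11' (large group) against the C9' methylene (small group), so the R catalyst should deliver hydride to the face giving 10'S against a negligible substrate bias, and catecholborane leaves the trisubstituted alkenes alone.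

**Step 10**
Reactants: 17 (10'S,11'S)-hydroxy TIB ester
Product: 18 (2E,6E,10S,11S)-1-(2,5-dimethoxy-3-methylphenyl)-3,7,11,15-tetramethylhexadeca-2,6,14-triene-10,11-diol
Conditions: LiAlH4, THF, reflux
Reagents that add atoms: none
Why: Reductive ester cleavage, helped by the C10' alkoxyaluminate that forms first and can pass hydride intramolecularly to the hindered acyl carbon, with no C–O bond at either stereocentre being broken.

**Step 11**
Reactants: 18 diol dimethyl ether
Product: 19 2-[(2E,6E,10S,11S)-10,11-dihydroxy-3,7,11,15-tetramethylhexadeca-2,6,14-trienyl]-6-methylcyclohexa-2,5-diene-1,4-dione (target)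
Conditions: (NH4)2Ce(NO3)6 (2.2 equiv), MeCN/H2O, 0 °C, 15 min
Reagents that add atoms: water, O (both quinone oxygens)
Why: Oxidative demethylation of a 1,4-dimethoxyarene by tetravalent cerium (two one-electron oxidations, water adds at the two oxygen-bearing ring carbons, methanol leaves), in which the electron-rich ring should be oxidised much faster than the glycol or the alkenes at 0 °C with a near-stoichiometric charge.

**Compound list**
1 | 6-methylhept-5-en-2-one (sulcatone) | CC(C)=CCCC(C)=O | starting material
2 | (R)-6-methylhept-5-en-2-ol | CC(C)=CCC[C@@H](C)O | intermediate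
3 | (S)-6-methylhept-5-en-2-yl 2,4,6-triisopropylbenzoate | CC(C)=CCC[C@H](C)OC(=O)c1c(C(C)C)cc(C(C)C)cc1C(C)C | intermediate
4 | 4-methoxy-2-methylphenol | COc1ccc(O)c(C)c1 | starting material
5 | 2-bromo-4-methoxy-6-methylphenol | COc1cc(C)c(O)c(Br)c1 | intermediate
6 | 1-bromo-2,5-dimethoxy-3-methylbenzene | COc1cc(C)c(OC)c(Br)c1 | intermediate
7 | (2E,6E)-farnesyl bromide | CC(C)=CCC/C(C)=C/CC/C(C)=C/CBr | starting material
8 | 2,5-dimethoxy-3-methylphenyllithium | [Li]c1cc(OC)cc(C)c1OC | intermediate
9 | 1-[(2E,6E)-3,7,11-trimethyldodeca-2,6,10-trienyl]-2,5-dimethoxy-3-methylbenzene | CC(C)=CCC/C(C)=C/CC/C(C)=C/Cc1cc(OC)cc(C)c1OC | intermediate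
10 | (6E,10E)-3-bromo-12-(2,5-dimethoxy-3-methylphenyl)-2,6,10-trimethyldodeca-6,10-dien-2-ol (racemic) | CC(C)(O)C(Br)CC/C(C)=C/CC/C(C)=C/Cc1cc(OC)cc(C)c1OC | intermediate
11 | 3-[(3E,7E)-9-(2,5-dimethoxy-3-methylphenyl)-3,7-dimethylnona-3,7-dienyl]-2,2-dimethyloxirane (racemic) | CC1(C)OC1CC/C(C)=C/CC/C(C)=C/Cc1cc(OC)cc(C)c1OC | intermediate
12 | (6E,10E)-12-(2,5-dimethoxy-3-methylphenyl)-2,6,10-trimethyldodeca-6,10-diene-2,3-diol (racemic) | CC(C)(O)C(O)CC/C(C)=C/CC/C(C)=C/Cc1cc(OC)cc(C)c1OC | intermediate
13 | (4E,8E)-10-(2,5-dimethoxy-3-methylphenyl)-4,8-dimethyldeca-4,8-dienal | O=CCC/C(C)=C/CC/C(C)=C/Cc1cc(OC)cc(C)c1OC | intermediate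
14 | (S)-2-lithio-6-methylhept-5-en-2-yl 2,4,6-triisopropylbenzoate | CC(C)=CCC[C@]([Li])(C)OC(=O)c1c(C(C)C)cc(C(C)C)cc1C(C)C | intermediate
15 | lithium (2E,6E,11S)-1-(2,5-dimethoxy-3-methylphenyl)-3,7,11,15-tetramethyl-11-(2,4,6-triisopropylbenzoyloxy)hexadeca-2,6,14-trien-10-olate (both C10' epimers) | CC(C)=CCC[C@](C)(OC(=O)c1c(C(C)C)cc(C(C)C)cc1C(C)C)C(O[Li])CC/C(C)=C/CC/C(C)=C/Cc1cc(OC)cc(C)c1OC | intermediate
16 | (2E,6E,11S)-1-(2,5-dimethoxy-3-methylphenyl)-3,7,11,15-tetramethyl-10-oxohexadeca-2,6,14-trien-11-yl 2,4,6-triisopropylbenzoate | CC(C)=CCC[C@](C)(OC(=O)c1c(C(C)C)cc(C(C)C)cc1C(C)C)C(=O)CC/C(C)=C/CC/C(C)=C/Cc1cc(OC)cc(C)c1OC | intermediate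
17 | (2E,6E,10S,11S)-1-(2,5-dimethoxy-3-methylphenyl)-10-hydroxy-3,7,11,15-tetramethylhexadeca-2,6,14-trien-11-yl 2,4,6-triisopropylbenzoate | CC(C)=CCC[C@](C)(OC(=O)c1c(C(C)C)cc(C(C)C)cc1C(C)C)[C@@H](O)CC/C(C)=C/CC/C(C)=C/Cc1cc(OC)cc(C)c1OC | intermediate
18 | (2E,6E,10S,11S)-1-(2,5-dimethoxy-3-methylphenyl)-3,7,11,15-tetramethylhexadeca-2,6,14-triene-10,11-diol | CC(C)=CCC[C@](C)(O)[C@@H](O)CC/C(C)=C/CC/C(C)=C/Cc1cc(OC)cc(C)c1OC | intermediate
19 | 2-[(2E,6E,10S,11S)-10,11-dihydroxy-3,7,11,15-tetramethylhexadeca-2,6,14-trienyl]-6-methylcyclohexa-2,5-diene-1,4-dione | CC(C)=CCC[C@](C)(O)[C@@H](O)CC/C(C)=C/CC/C(C)=C/CC1=CC(=O)C=C(C)C1=O | target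

Total step count: 11
Longest linear sequence: 9 steps (steps 3 to 11, from 4 to 19)

**Steps most likely to fail**

Step 8. Deprotonation of 3 may stay incomplete, so that free s-BuLi consumes the aldehyde. Proton transfer from 13 (enolisation) may compete with addition. Oxidation of the crowded alkoxide may be slow enough for acyl migration to set in on warming.
The fallback sets out from 3 and 13 and comes back at 16. It separates carbanion formation from C–C bond formation and raises the electrophile to the acid level.
- Lithiated 3 is quenched with Me3SnCl to the isolable tertiary stannane F1. Substitution is retentive, and the descriptor becomes R only through the priority change.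
- 13 is oxidised (NaClO2, NaH2PO4, 2-methylbut-2-ene, t-BuOH/H2O) to the carboxylic acid F2.
- F2 is coupled (EDC, MeNHOMe, CH2Cl2) to the Weinreb amide F3.
- Tin–lithium exchange of F1 with n-BuLi (THF, −78 °C) regenerates 14 free of any other base. Acylation of 14 by F3 through the chelated tetrahedral intermediate should give 16 directly.

Step 9. Hydride transfer at a carbonyl flanked by a fully substituted carbon may be sluggish. Facial selectivity may also be poor if the ester group disturbs binding to the catalyst.
The fallback sets out from 16 and comes back at 17. It replaces asymmetric reduction by separation of diastereomers with recycling.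
- NaBH4 in MeOH at 0 °C reduces 16 without selectivity to 17 and the 10'R epimer F4.
- Because C11' is fixed, the two are diastereomers and are separated by chromatography.
- F4 is returned to 16 with Dess–Martin periodinane and put through again.

Step 11. Tetravalent cerium may cleave the glycol C–C bond, or the side chain may be over-oxidised, in competition with ring oxidation.
The fallback sets out from 18 and comes back at 19. It masks the glycol during the oxidation.
- 2,2-Dimethoxypropane and PPTS in CH2Cl2 convert 18 into the acetonide F5.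
- (NH4)2Ce(NO3)6 in MeCN/H2O at 0 °C gives the quinone acetonide F6.
- Aqueous AcOH at 40 °C, which the quinone and the alkenes should tolerate, releases 19.

**Further compounds**
F1 | step 8 | (R)-6-methyl-2-(trimethylstannyl)hept-5-en-2-yl 2,4,6-triisopropylbenzoate | CC(C)=CCC[C@]([Sn](C)(C)C)(C)OC(=O)c1c(C(C)C)cc(C(C)C)cc1C(C)C
F2 | step 8 | (4E,8E)-10-(2,5-dimethoxy-3-methylphenyl)-4,8-dimethyldeca-4,8-dienoic acid | OC(=O)CC/C(C)=C/CC/C(C)=C/Cc1cc(OC)cc(C)c1OC
F3 | step 8 | (4E,8E)-10-(2,5-dimethoxy-3-methylphenyl)-N-methoxy-N,4,8-trimethyldeca-4,8-dienamide | CON(C)C(=O)CC/C(C)=C/CC/C(C)=C/Cc1cc(OC)cc(C)c1OC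
F4 | step 9 | (2E,6E,10R,11S)-1-(2,5-dimethoxy-3-methylphenyl)-10-hydroxy-3,7,11,15-tetramethylhexadeca-2,6,14-trien-11-yl 2,4,6-triisopropylbenzoate | CC(C)=CCC[C@](C)(OC(=O)c1c(C(C)C)cc(C(C)C)cc1C(C)C)[C@H](O)CC/C(C)=C/CC/C(C)=C/Cc1cc(OC)cc(C)c1OC
F5 | step 11 | 10',11'-O-isopropylidene derivative (acetonide) of 18, configuration at C10' and C11' unchanged | CC(C)=CCC[C@]1(C)OC(C)(C)O[C@H]1CC/C(C)=C/CC/C(C)=C/Cc1cc(OC)cc(C)c1OC
F6 | step 11 | 10',11'-O-isopropylidene derivative (acetonide) of 19, configuration at C10' and C11' unchanged | CC(C)=CCC[C@]1(C)OC(C)(C)O[C@H]1CC/C(C)=C/CC/C(C)=C/CC1=CC(=O)C=C(C)C1=O
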